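The cyclobutane C1–C4 carries its two carboxyl carbons cis on C1 and C2, and one methyl plus one pyrone on each of C3 and C4. If those carboxyl carbons are read as the ends of a four-carbon diene, the four-membered ring becomes part of a bicyclo[4.2.0]octa-2,4-diene, a valence isomer of an open-chain tetraene. Heating the (2E,4Z,6Z,8Z)-2,9-dipyronyldecatetraene should form C3–C4 by 8π conrotation and C1–C2 by 6π disrotation. This sets both rings and all four stereocentres of a meso bicycle in one operation. Oxidative excision of the diene, anhydride closure and alkaloid-mediated methanolysis then break the symmetry.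

Key step: step 10

Notation: Pyr = 4-methoxy-3-methyl-2-oxo-2H-pyran-6-yl. In the target numbering, C1 bears CO2Me, C2 bears CO2H, C3 is next to C2 and C4 is next to C1. In this numbering the target is (1R,2S,3R,4S): CO2Me, CO2H and both methyls lie on one face, and both Pyr groups and both ring hydrogens lie on the other.

Assumption: quinidine is taken to direct methanol to the carbonyl on the R-configured methine of the meso anhydride, by analogy with simple cis-fused bicyclic succinic anhydrides (where CIP priorities make the corresponding methine S); quinine acts as its pseudoenantiomer, so the same step with quinine applies if a trial shows the opposite sense.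

Step 1
Reactants: 1 ethyl 2-methylacetoacetate; 2 methyl 2,2-dimethoxypropanoate
Product: 4 ethyl 6,6-dimethoxy-2-methyl-3,5-dioxoheptanoate, via dilithium dianion 3 (not isolated)
Conditions: 1, LiN(i-Pr)2 (3.1 equiv), THF, –78 → 0 °C; 2, –78 °C → rt; AcOH quench
Reagents that add atoms: none
Why: This is a γ-selective Claisen acylation of a β-keto ester dianion, in which the more reactive terminal carbanion attacks the non-enolisable ketal ester and the extra equivalent of base takes up the acidic proton of the tricarbonyl product.

Step 2
Reactants: 4 ethyl 6,6-dimethoxy-2-methyl-3,5-dioxoheptanoate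
Product: 5 6-(1,1-dimethoxyethyl)-4-hydroxy-3-methyl-2H-pyran-2-one
Conditions: DBU (1.5 equiv), PhMe, 80 °C; cold aq citric acid work-up
Reagents that add atoms: none
Why: In this base-induced lactonisation of a 3,5-dioxo ester the C5 enolate oxygen attacks the ethyl ester, ethoxide leaves, the delocalised 4-hydroxy-2-pyrone forms as the sink, and the ketal is inert to the amidine base.

Step 3
Reactants: 5 6-(1,1-dimethoxyethyl)-4-hydroxy-3-methyl-2H-pyran-2-one
Product: 6 6-(1,1-dimethoxyethyl)-4-methoxy-3-methyl-2H-pyran-2-one
Conditions: Me2SO4 (1.2 equiv), K2CO3 (2 equiv), acetone, reflux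
Reagents that add atoms: dimethyl sulfate, COS(=O)(=O)OC
Why: O-alkylation of the vinylogous acid with dimethyl sulfate and carbonate in acetone is the standard entry to the 4-methoxy-2-pyrone series and not to the isomeric 2-methoxy-4-pyrone.

Step 4
Reactants: 6 6-(1,1-dimethoxyethyl)-4-methoxy-3-methyl-2H-pyran-2-one
Product: 7 6-acetyl-4-methoxy-3-methyl-2H-pyran-2-one
Conditions: TFA/H2O (9:1), CH2Cl2, 0 °C → rt
Reagents that add atoms: water, O
Why: Acid-catalysed ketal hydrolysis frees the ketone, while the 4-methoxy-2-pyrone, a vinylogous ester within a delocalised ring, tolerates aqueous acid at room temperature.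

Step 5
Reactants: 7 6-acetyl-4-methoxy-3-methyl-2H-pyran-2-one; 8 [3-(trimethylsilyl)prop-2-yn-1-yl]triphenylphosphonium bromide
Product: 10 4-methoxy-3-methyl-6-[(2E)-5-(trimethylsilyl)pent-2-en-4-yn-2-yl]-2H-pyran-2-one and 11 its (2Z) isomer (separated on SiO2), via propargylidene ylide 9 (not isolated)
Conditions: 8, NaN(SiMe3)2, THF, –78 °C; 7, –78 °C → rt; chromatography
Reagents that add atoms: none
Why: In this Wittig olefination with a semi-stabilised propargylic ylide the electron-poor acyl pyrone is a reactive ketone, little preference between the methyl and the flat pyrone is expected, and this suits the plan because step 8 consumes the two isomers one to one (any surplus isomer can be re-equilibrated by sensitised irradiation).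

Step 6
Reactants: 10 (2E)-silyl enyne
Product: 12 6-[(2E)-5-bromopent-2-en-4-yn-2-yl]-4-methoxy-3-methyl-2H-pyran-2-one
Conditions: NBS (1.1 equiv), AgNO3 (10 mol %), acetone, rt, dark
Reagents that add atoms: N-bromosuccinimide, O=C1CCC(=O)N1Br
Why: Silver-catalysed bromodesilylation of an alkynylsilane (ipso substitution through a silver acetylide) is much faster than bromination of the deactivated pyrone or of the trisubstituted alkene, and it leaves the alkene geometry untouched.

Step 7
Reactants: 11 (2Z)-silyl enyne
Product: 13 4-methoxy-3-methyl-6-[(2Z)-pent-2-en-4-yn-2-yl]-2H-pyran-2-one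
Conditions: K2CO3 (0.2 equiv), MeOH/CH2Cl2, 0 °C
Reagents that add atoms: none
Why: Carbonate-catalysed methanolysis of the C(sp)–Si bond is fast at 0 °C, where the methoxypyrone is not opened and the Z alkene is not disturbed.

Step 8
Reactants: 12 (2E)-bromo enyne; 13 (2Z)-terminal enyne
Product: 14 (2E,8Z)-2,9-di(Pyr)deca-2,8-diene-4,6-diyne
Conditions: CuCl (10 mol %), NH2OH·HCl (0.3 equiv), n-BuNH2 (3 equiv), THF/H2O, 0 °C, slow addition of 12
Reagents that add atoms: none
Why: In this Cadiot–Chodkiewicz coupling the acetylide of monovalent copper derived from 13 substitutes the bromoalkyne 12, hydroxylamine keeps the copper reduced so that oxidative homocoupling to the isomeric E,E and Z,Z diynes is suppressed, and the low temperature and short contact time protect the pyrones from the amine.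

Step 9
Reactants: 14 (2E,8Z)-dienediyne
Product: 15 (2E,4Z,6Z,8Z)-2,9-di(Pyr)deca-2,4,6,8-tetraene
Conditions: Zn dust activated with Cu(OAc)2 and AgNO3, MeOH/H2O/THF, rt, Ar, dark; filtration, cold and dark handling
Reagents that add atoms: none
Why: In this cis-selective semireduction of conjugated alkynes with copper/silver-activated zinc in a protic medium, both hydrogens reach each triple bond from the same side to give the 4Z,6Z-diene, reduction stops at the alkene stage, the trisubstituted end alkenes and the pyrones are not touched, and the absence of a hydrogenation catalyst avoids over-reduction and geometric scrambling.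

Step 10
Reactants: 15 (2E,4Z,6Z,8Z)-tetraene
Product: 17 (1R,6S,7R,8S)-7,8-dimethyl-7,8-di(Pyr)bicyclo[4.2.0]octa-2,4-diene (meso; cis-fused, both Pyr exo on the face of the ring-fusion hydrogens, both methyls endo), via cis-cyclooctatriene 16 (not isolated)
Conditions: PhMe (0.005 M, degassed), BHT (5 mol %), 100 °C, sealed tube, dark
Reagents that add atoms: none
Why: Proposed new method: in its helical all-s-cis conformer 15 is set up for a thermally allowed 8π conrotatory closure that joins chain carbons 2 and 9 (target C3–C4) to give the eight-membered triene 16, whose ring triene then closes by a thermally allowed 6π disrotation between chain carbons 3 and 8 (target C1–C2), creating the cyclobutane and the cyclohexadiene together. The closest known reaction type is the 8π/6π cascade of conjugated tetraenes with a central Z,Z-diene, which is established for pyrone-capped chains that generate one quaternary carbon but not for two adjacent ones. C3 and C4 are controlled by alkene geometry, since the 2E end holds its pyrone outward and the 8Z end holds it inward, so rotation of both termini in the same sense places the two pyrones on one face and the two methyls on the other, and both helical senses lead to the same meso product. C1 and C2 are controlled by the disrotatory mode, which within the ring can only give a cis fusion. The one selectivity that has to be earned is the direction of this disrotation relative to C3/C4, and it should favour 17 because the alternative pushes two pyrones instead of two methyls under the cyclohexadiene, and because the 6π step is reversible at this temperature so the less crowded isomer should also accumulate thermodynamically. High dilution, exclusion of light, oxygen and acid, and the absence of any transition metal keep the end-alkene geometries intact and so protect the cis outcome.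

Step 11
Reactants: 17 meso bicyclooctadiene
Product: 18 (1R,2S,3R,4S)-3,4-dimethyl-3,4-di(Pyr)cyclobutane-1,2-dicarboxylic acid (meso)
Conditions: OsO4 (5 mol %), KHSO5 (9 equiv, as 2KHSO5·KHSO4·K2SO4), DMF, rt
Reagents that add atoms: potassium peroxymonosulfate, [K+].[O-]S(=O)(=O)OO
Why: In this osmium-catalysed oxidative alkene cleavage with peroxymonosulfate, OsO4 adds to the two unhindered cis-disubstituted alkenes from the open convex face, each osmate fragments and the aldehydes are oxidised on to acids in the same acidic medium so that C1–H and C2–H do not epimerise, whereas the pyrone double bonds are tri- and tetrasubstituted, delocalised and shielded by a quaternary carbon.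

Step 12
Reactants: 18 meso diacid
Product: 19 (1R,5S,6R,7S)-6,7-dimethyl-6,7-di(Pyr)-3-oxabicyclo[3.2.0]heptane-2,4-dione (meso)
Conditions: Ac2O, PhMe, 60 °C; evaporation
Reagents that add atoms: none
Why: In this dehydrative ring closure through a mixed anhydride only the cis-1,2-diacid can form the five-membered anhydride, the mirror plane is kept, and the moderate temperature avoids enolisation at C1 and C2.

Step 13
Reactants: 19 meso anhydride
Product: 20 target, (1S,2R,3S,4R)-2-(methoxycarbonyl)-3,4-dimethyl-3,4-di(Pyr)cyclobutane-1-carboxylic acid by IUPAC numbering, which is (1R,2S,3R,4S) in the target numbering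
Conditions: quinidine (1.1 equiv), MeOH (5 equiv), PhMe, –55 °C; aq HCl wash (alkaloid recovered)
Reagents that add atoms: methanol, CO
Why: In this cinchona-alkaloid-mediated desymmetrising alcoholysis of a meso cyclic anhydride the quinuclidine nitrogen activates methanol as a chiral general base and delivers it to one of the two enantiotopic carbonyls, here the one on C1, so no stereocentre is made or touched and the meso array becomes the single enantiomer.

Compound list
1 | ethyl 2-methylacetoacetate (racemic) | CCOC(=O)C(C)C(C)=O | starting material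
2 | methyl 2,2-dimethoxypropanoate | COC(C)(OC)C(=O)OC | starting material
3 | dilithium dianion of 1 | C=C([O-])C(C)=C([O-])OCC.[Li+].[Li+] | intermediate
4 | ethyl 6,6-dimethoxy-2-methyl-3,5-dioxoheptanoate | CCOC(=O)C(C)C(=O)CC(=O)C(C)(OC)OC | intermediate
5 | 6-(1,1-dimethoxyethyl)-4-hydroxy-3-methyl-2H-pyran-2-one | COC(C)(OC)c1cc(O)c(C)c(=O)o1 | intermediate
6 | 6-(1,1-dimethoxyethyl)-4-methoxy-3-methyl-2H-pyran-2-one | COC(C)(OC)c1cc(OC)c(C)c(=O)o1 | intermediate
7 | 6-acetyl-4-methoxy-3-methyl-2H-pyran-2-one | CC(=O)c1cc(OC)c(C)c(=O)o1 | intermediate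
8 | [3-(trimethylsilyl)prop-2-yn-1-yl]triphenylphosphonium bromide | C[Si](C)(C)C#CC[P+](c1ccccc1)(c1ccccc1)c1ccccc1.[Br-] | starting material
9 | [3-(trimethylsilyl)prop-2-yn-1-ylidene]triphenylphosphorane | C[Si](C)(C)C#CC=P(c1ccccc1)(c1ccccc1)c1ccccc1 | intermediate
10 | 4-methoxy-3-methyl-6-[(2E)-5-(trimethylsilyl)pent-2-en-4-yn-2-yl]-2H-pyran-2-one | C[Si](C)(C)C#C/C=C(\C)c1cc(OC)c(C)c(=O)o1 | intermediate
11 | 4-methoxy-3-methyl-6-[(2Z)-5-(trimethylsilyl)pent-2-en-4-yn-2-yl]-2H-pyran-2-one | C[Si](C)(C)C#C/C=C(/C)c1cc(OC)c(C)c(=O)o1 | intermediate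
12 | 6-[(2E)-5-bromopent-2-en-4-yn-2-yl]-4-methoxy-3-methyl-2H-pyran-2-one | BrC#C/C=C(\C)c1cc(OC)c(C)c(=O)o1 | intermediate
13 | 4-methoxy-3-methyl-6-[(2Z)-pent-2-en-4-yn-2-yl]-2H-pyran-2-one | C#C/C=C(/C)c1cc(OC)c(C)c(=O)o1 | intermediate
14 | (2E,8Z)-2,9-di(Pyr)deca-2,8-diene-4,6-diyne | Cc1c(OC)cc(oc1=O)/C(C)=C/C#CC#C/C=C(/C)c2cc(OC)c(C)c(=O)o2 | intermediate
15 | (2E,4Z,6Z,8Z)-2,9-di(Pyr)deca-2,4,6,8-tetraene | Cc1c(OC)cc(oc1=O)/C(C)=C/C=C\C=C/C=C(/C)c2cc(OC)c(C)c(=O)o2 | intermediate
16 | cis-(7R,8S)-7,8-dimethyl-7,8-di(Pyr)cycloocta-1,3,5-triene (meso) | C[C@]1(c2cc(OC)c(C)c(=O)o2)/C=C\C=C/C=C\[C@@]1(C)c3cc(OC)c(C)c(=O)o3 | intermediate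
17 | (1R,6S,7R,8S)-7,8-dimethyl-7,8-di(Pyr)bicyclo[4.2.0]octa-2,4-diene (meso, Pyr exo) | C1=CC=C[C@@H]2[C@H]1[C@@](C)(c3cc(OC)c(C)c(=O)o3)[C@@]2(C)c4cc(OC)c(C)c(=O)o4 | intermediate
18 | (1R,2S,3R,4S)-3,4-dimethyl-3,4-di(Pyr)cyclobutane-1,2-dicarboxylic acid (meso) | OC(=O)[C@@H]1[C@H](C(=O)O)[C@@](C)(c2cc(OC)c(C)c(=O)o2)[C@@]1(C)c3cc(OC)c(C)c(=O)o3 | intermediate
19 | (1R,5S,6R,7S)-6,7-dimethyl-6,7-di(Pyr)-3-oxabicyclo[3.2.0]heptane-2,4-dione (meso) | O=C1OC(=O)[C@@H]2[C@H]1[C@@](C)(c3cc(OC)c(C)c(=O)o3)[C@@]2(C)c4cc(OC)c(C)c(=O)o4 | intermediate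
20 | (1S,2R,3S,4R)-2-(methoxycarbonyl)-3,4-dimethyl-3,4-di(Pyr)cyclobutane-1-carboxylic acid | COC(=O)[C@@H]1[C@H](C(=O)O)[C@@](C)(c2cc(OC)c(C)c(=O)o2)[C@@]1(C)c1cc(OC)c(C)c(=O)o1 | target

Total step count: 13. Longest linear sequence: 12 (steps 1–5, 6 or 7, 8–13).

Steps most likely to fail

Step 10.
- **What may go wrong:** The closure may be too slow or thermodynamically uphill, because two adjacent quaternary carbons are made and both termini carry an inward group. An antarafacial [1,7]-hydrogen shift from the inward methyl could compete. Thermal E/Z scrambling of an end alkene would divert material to the trans-dipyronyl series. Disrotation in the unwanted direction is also possible.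
- **Fallback:** This is a template-directed [2+2] photocycloaddition (known chemistry) that sets out from 7 and comes back at 18. Horner–Wadsworth–Emmons olefination of 7 with tert-butyl diethylphosphonoacetate (NaH, THF) should give tert-butyl (E)-3-(Pyr)but-2-enoate F1. TFA in CH2Cl2 then frees (E)-3-(Pyr)but-2-enoic acid F2. Double esterification with naphthalene-1,8-diol (EDC·HCl, DMAP) gives naphthalene-1,8-diyl bis[(E)-3-(Pyr)but-2-enoate] F3, in which the peri positions hold the two alkenes parallel and head to head. Irradiation (365 nm, or thioxanthone-sensitised) should close the template-bound cyclobutane diester F4. Each E alkene keeps its geometry, so F4 has the carboxyls cis, the pyrones cis, and each pyrone trans to the neighbouring carboxyl. LiOH/H2O2 in THF/H2O at 0 °C cleaves the labile aryl esters to 18.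

Step 9.
- **What may go wrong:** Reduction may stall at an enyne stage or run on past the tetraene. The new Z alkenes may isomerise on the metal surface. The tetraene may decay during isolation.
- **Fallback:** The two central Z alkenes are installed before the halves are joined. The sequence sets out from 12 and 13 and comes back at 15. Diimide (2-nitrobenzenesulfonyl hydrazide, Et3N) transfers hydrogen syn to the bromoalkyne of 12 and should give 6-[(2E,4Z)-5-bromopenta-2,4-dien-2-yl]-4-methoxy-3-methyl-2H-pyran-2-one F5. Anti-selective hydroboration of 13 with pinacolborane ([Rh(cod)Cl]2, P(i-Pr)3, Et3N) should give the (2Z,4Z)-dienyl pinacol boronate F6. Suzuki–Miyaura coupling of F5 with F6 (Pd(PPh3)4, aq K3PO4, THF, rt) proceeds with retention at both partners and delivers 15.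

Step 13.
- **What may go wrong:** The quaternary carbons next to the reacting methines may weaken the recognition of the anhydride by the alkaloid, leading to poor discrimination between the enantiotopic carbonyls or sluggish opening.
- **Fallback:** This is a classical resolution that sets out from 19 and comes back at 20. Unselective methanolysis (MeOH, DMAP) gives 20 together with its mirror image, the (1R,2S,3R,4S)-hemiester by IUPAC numbering, F7. Fractional crystallisation with 1-phenylethylamine (one enantiomer, whichever gives the less soluble salt of 20) isolates the 1-phenylethylammonium salt of 20 F8, and dilute acid then releases 20. The unwanted F7 is saponified back to 18 and recycled through step 12.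

Further compounds
F1 | step 10 | tert-butyl (E)-3-(Pyr)but-2-enoate | CC(C)(C)OC(=O)/C=C(\C)c1cc(OC)c(C)c(=O)o1
F2 | step 10 | (E)-3-(Pyr)but-2-enoic acid | OC(=O)/C=C(\C)c1cc(OC)c(C)c(=O)o1
F3 | step 10 | naphthalene-1,8-diyl bis[(E)-3-(Pyr)but-2-enoate] | O=C(/C=C(\C)c1cc(OC)c(C)c(=O)o1)Oc1cccc2cccc(OC(=O)/C=C(\C)c3cc(OC)c(C)c(=O)o3)c12
F4 | step 10 | naphthalene-1,8-diyl (1R,2S,3R,4S)-3,4-dimethyl-3,4-di(Pyr)cyclobutane-1,2-dicarboxylate (cyclic, meso) | O=C(Oc2cccc3cccc(O5)c23)[C@@H]1[C@H](C5=O)[C@@](C)(c6cc(OC)c(C)c(=O)o6)[C@@]1(C)c7cc(OC)c(C)c(=O)o7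
F5 | step 9 | 6-[(2E,4Z)-5-bromopenta-2,4-dien-2-yl]-4-methoxy-3-methyl-2H-pyran-2-one | Br/C=C\C=C(/C)c1cc(OC)c(C)c(=O)o1
F6 | step 9 | 4-methoxy-3-methyl-6-[(2Z,4Z)-5-(4,4,5,5-tetramethyl-1,3,2-dioxaborolan-2-yl)penta-2,4-dien-2-yl]-2H-pyran-2-one | CC1(C)OB(OC1(C)C)/C=C\C=C(\C)c1cc(OC)c(C)c(=O)o1
F7 | step 13 | (1R,2S,3R,4S)-2-(methoxycarbonyl)-3,4-dimethyl-3,4-di(Pyr)cyclobutane-1-carboxylic acid (enantiomer of 20) | COC(=O)[C@H]1[C@@H](C(=O)O)[C@](C)(c2cc(OC)c(C)c(=O)o2)[C@]1(C)c3cc(OC)c(C)c(=O)o3
F8 | step 13 | 1-phenylethylammonium salt of 20 (amine stereocentre left unspecified in the SMILES) | COC(=O)[C@@H]1[C@H](C(=O)[O-])[C@@](C)(c2cc(OC)c(C)c(=O)o2)[C@@]1(C)c3cc(OC)c(C)c(=O)o3.CC([NH3+])c4ccccc4
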